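**Retrosynthetic overview**
- The target is 5-O-methylxylerythrin; the last disconnection is the O–CH3 bond on the strongly acidic 5-OH of xylerythrin.
- Xylerythrin's butenolide (lactone C–O and the C3=C3a bond) is disconnected to polyporic acid plus 4-hydroxyphenylacetic acid, joined by O-acylation and intramolecular Knoevenagel condensation (Perkin-type), isolated as the diacetate.
- Polyporic acid comes from 2,5-diphenyl-1,4-benzoquinone by dibromination and hydroxide substitution.
- Ring order: the six-membered carbocycle is bought intact; the butenolide is the only ring formed (step 3).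

Assumption: the target has no stereocentre and no stereogenic double bond (the exocyclic alkene is locked in the fused rings), so it is achiral and no stereocontrol is needed. Polyporic acid is made here because it is sold only in small quantities.

**Step 1**
Reactants: 1 2,5-diphenyl-1,4-benzoquinone
Product: 2 3,6-dibromo-2,5-diphenyl-1,4-benzoquinone
Conditions: Br2 (2.5 equiv), AcOH, 100 °C
Reagents that add atoms: bromine, BrBr
Why: The two quinone C–H positions undergo bromine addition then dehydrobromination (net vinylic substitution), while the phenyl rings, deactivated by the quinone, are left alone; no stereocentre is formed.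

**Step 2**
Reactants: 2 3,6-dibromo-2,5-diphenyl-1,4-benzoquinone
Product: 4 polyporic acid (2,5-dihydroxy-3,6-diphenyl-1,4-benzoquinone), via disodium polyporate 3 (not isolated)
Conditions: aq NaOH (5 equiv), 1,4-dioxane, N2, 80 °C; then 2 M HCl
Reagents that add atoms: sodium hydroxide, [Na+].[OH-]
Why: Each bromide sits on the β-carbon of a vinylogous acyl bromide, so hydroxide substitutes it by conjugate addition–elimination (vinylic nucleophilic substitution), and the stable bis-enolate 3 gives the vinylogous acid 4 on acidification.

**Step 3**
Reactants: 4 polyporic acid; 5 4-hydroxyphenylacetic acid (1.05 equiv)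
Product: 8 xylerythrin diacetate (5-acetoxy-3-(4-acetoxyphenyl)-4,7-diphenyl-1-benzofuran-2,6-dione), via mixed anhydride 6 (not isolated), via quinone arylacetate ester 7 (not isolated)
Conditions: Ac2O, NaOAc, 120 °C
Reagents that add atoms: acetic anhydride, CC(=O)OC(C)=O
Why: In this Perkin-type annulation, mixed anhydride 6 O-acylates one enolic OH, the activated ArCH2 of ester 7 adds to the adjacent quinone carbonyl (intramolecular Knoevenagel/aldol) and dehydrates to the butenolide while Ac2O caps the other two OH groups; the symmetry of 4 allows only one regioisomer and no stereocentre is created.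

**Step 4**
Reactants: 8 xylerythrin diacetate
Product: 9 xylerythrin (5-hydroxy-3-(4-hydroxyphenyl)-4,7-diphenyl-1-benzofuran-2,6-dione)
Conditions: conc. HCl (cat.), AcOH–H2O, 90 °C
Reagents that add atoms: none
Why: Acid-catalysed ester hydrolysis removes the labile enol acetate (a vinylogous anhydride) and the aryl acetate, and the conjugated enol lactone is the thermodynamic form under acid, so it re-closes if it opens.

**Step 5**
Reactants: 9 xylerythrin
Product: 10 5-O-methylxylerythrin (3-(4-hydroxyphenyl)-5-methoxy-4,7-diphenyl-1-benzofuran-2,6-dione), the target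
Conditions: CH2N2 (1.05 equiv, Et2O), THF, 0 °C; AcOH quench
Reagents that add atoms: diazomethane, C=[N+]=[N-]
Why: The 5-OH is a doubly vinylogous carboxylic acid, far more acidic than the phenol, so it alone protonates diazomethane fast enough to be O-methylated (diazomethane esterification), and the fully substituted ring alkenes resist dipolar cycloaddition.

**Compound list**
1 | 2,5-diphenyl-1,4-benzoquinone | O=C1C=C(c2ccccc2)C(=O)C=C1c1ccccc1 | starting material
2 | 3,6-dibromo-2,5-diphenyl-1,4-benzoquinone | O=C1C(Br)=C(c2ccccc2)C(=O)C(Br)=C1c1ccccc1 | intermediate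
3 | disodium polyporate (formed in the flask) | [Na+].[Na+].[O-]C1=C(c2ccccc2)C(=O)C([O-])=C(c2ccccc2)C1=O | intermediate
4 | polyporic acid (2,5-dihydroxy-3,6-diphenyl-1,4-benzoquinone) | OC1=C(c2ccccc2)C(=O)C(O)=C(c2ccccc2)C1=O | intermediate
5 | 4-hydroxyphenylacetic acid | OC(=O)Cc1ccc(O)cc1 | starting material
6 | (4-acetoxyphenyl)acetic acetic anhydride (formed in the flask) | CC(=O)OC(=O)Cc1ccc(OC(C)=O)cc1 | intermediate
7 | 2-acetoxy-5-[(4-acetoxyphenyl)acetoxy]-3,6-diphenyl-1,4-benzoquinone (formed in the flask) | CC(=O)OC1=C(c2ccccc2)C(=O)C(OC(=O)Cc2ccc(OC(C)=O)cc2)=C(c2ccccc2)C1=O | intermediate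
8 | xylerythrin diacetate | CC(=O)OC1=C(c2ccccc2)C2=C(c3ccc(OC(C)=O)cc3)C(=O)OC2=C(c2ccccc2)C1=O | intermediate
9 | xylerythrin | OC1=C(c2ccccc2)C2=C(c3ccc(O)cc3)C(=O)OC2=C(c2ccccc2)C1=O | intermediate
10 | 5-O-methylxylerythrin (CNP0282683.0) | COC1=C(c2ccccc2)C2=C(c3ccc(O)cc3)C(=O)OC2=C(c2ccccc2)C1=O | target

**Step count and risks**
Total steps: 5. Longest linear sequence: 5 (1 → 2 → 4 → 8 → 9 → 10).

The three steps most likely to fail:

Step 3 (annulation). Symmetrical 4 can react twice to give a bis-lactone, and acetyl/arylacetyl scrambling can lower the yield. The fallback desymmetrises the quinone before the ring is made. It sets out from 2: NaOMe in MeOH replaces both bromides to give 2,5-dimethoxy-3,6-diphenyl-1,4-benzoquinone F1. One equivalent of NaOH in aqueous dioxane, then acidification, hydrolyses only one vinylogous ester (the mono-anion shuts down the second) to give 2-hydroxy-5-methoxy-3,6-diphenyl-1,4-benzoquinone F2. Heating F2 with 5 in Ac2O/NaOAc can annulate only at the single free OH and gives 5-O-methylxylerythrin 4'-acetate F3. Acid-catalysed methanolysis of the aryl acetate (HCl, MeOH, 40 °C) comes back to the route at 10, so steps 4 and 5 are no longer needed.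

Step 4 (deacetylation). Hydrolysing the aryl acetate may open or degrade the enol lactone. The fallback carries the phenol as a methyl ether and unmasks it without hydrolysis. It sets out from 4: the same Ac2O/NaOAc annulation, run with commercial 4-methoxyphenylacetic acid in place of 5, gives 5-O-acetyl-4'-O-methylxylerythrin F4. BBr3 in CH2Cl2 (−78 °C to rt, aqueous work-up) cleaves the aryl methyl ether and the labile enol acetate and comes back to the route at 9.

Step 5 (selective methylation). Diazomethane may also methylate the phenol, attack another oxygen of the ambident anion, or add to the quinone methide. The fallback forms the C5–OMe bond from methanol instead of the O–CH3 bond from an electrophile. It sets out from 9: refluxing in MeOH with catalytic H2SO4 etherifies only the vinylogous acid by addition of methanol and loss of water (vinylogous Fischer esterification), which a phenol cannot undergo, and comes back to the route at 10. It makes no new compound (F0).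

**Further compounds**
F1 | step 3 | 2,5-dimethoxy-3,6-diphenyl-1,4-benzoquinone | COC1=C(c2ccccc2)C(=O)C(OC)=C(c2ccccc2)C1=O
F2 | step 3 | 2-hydroxy-5-methoxy-3,6-diphenyl-1,4-benzoquinone | COC1=C(c2ccccc2)C(=O)C(O)=C(c2ccccc2)C1=O
F3 | step 3 | 5-O-methylxylerythrin 4'-acetate (3-(4-acetoxyphenyl)-5-methoxy-4,7-diphenyl-1-benzofuran-2,6-dione) | COC1=C(c2ccccc2)C2=C(c3ccc(OC(C)=O)cc3)C(=O)OC2=C(c2ccccc2)C1=O
F4 | step 4 | 5-O-acetyl-4'-O-methylxylerythrin (5-acetoxy-3-(4-methoxyphenyl)-4,7-diphenyl-1-benzofuran-2,6-dione) | CC(=O)OC1=C(c2ccccc2)C2=C(c3ccc(OC)cc3)C(=O)OC2=C(c2ccccc2)C1=O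
F0 | step 5 | none | none
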